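## Retrosynthetic overview

1. Numbering: C1 is the ring carbon bearing the exocyclic CH2, C2–C4 CH2, C5 CHMe, C6 CHOH, C7 CH–O (lactone), C8 lactone CH, C9 CH2, C10/C11 epoxide (Me on C11), C12–C13 CH2, C14 CHOH; target = 5S,6R,7R,8S,10R,11R,14R.
2. Epoxide last: Shi epoxidation of the 10E olefin of the finished macrocycle.
3. 14-membered ring second: ligand-controlled Nozaki–Hiyama–Kishi closure of C14–C1 (vinyl iodide onto aldehyde).
4. γ-Lactone first: chelation-controlled indium Barbier union (C7–C8) of an East α-aminoxy aldehyde and a West (Z)-2-(bromomethyl)dienoate.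
5. East from an achiral enal by organocascade transfer hydrogenation/α-aminoxylation (C5 and C6 set first); West from an alkyne by carboalumination and a new bromide-triggered Michael–HWE olefination.

Assumption: hept-6-yn-2-one, tert-butyldimethyl(pent-4-yn-1-yloxy)silane and all named reagents and catalysts are taken as commercially available.

## Route

Step 1
Reactants: 1 hept-6-yn-2-one
Product: 2 6-iodohept-6-en-2-one
Conditions: NaI, TMSCl, H2O (0.5 equiv), MeCN, 25 °C
Reagents that add atoms: sodium iodide [Na+].[I-]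
Why: HI made in situ adds across the terminal alkyne in Markovnikov fashion (hydroiodination) to give the 2-iodo-1-alkene needed for the later ring closure; no stereocenter is formed.

Step 2
Reactants: 2 6-iodohept-6-en-2-one
Product: 4 (2E)-7-iodo-3-methylocta-2,7-dienal (E/Z mixture), via azadiene 3 (not isolated)
Conditions: diethyl [2-(cyclohexylamino)vinyl]phosphonate, NaH, THF, 0 to 25 °C; then aq. oxalic acid, toluene, 25 °C
Reagents that add atoms: diethyl [(E)-2-(cyclohexylamino)ethenyl]phosphonate CCOP(=O)(OCC)/C=C/NC1CCCCC1; water O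
Why: Nagata two-carbon formyl olefination (Horner–Wadsworth–Emmons reaction of the metallated phosphonate, then imine hydrolysis) turns the methyl ketone into the β-methyl enal, and the E/Z ratio does not matter because the next step is stereoconvergent.

Step 3
Reactants: 4 (2E)-7-iodo-3-methylocta-2,7-dienal (E/Z mixture)
Product: 6 (2R,3S)-7-iodo-3-methyl-2-(phenylaminooxy)oct-7-enal, via saturated aldehyde 5 (not isolated)
Conditions: (S)-2-tert-butyl-3-methylimidazolidin-4-one trichloroacetate (20 mol %; antipode of the catalyst that reduces β-methylcinnamaldehyde to (S)-3-phenylbutanal), Hantzsch ester (diethyl 2,6-dimethyl-1,4-dihydropyridine-3,5-dicarboxylate), CHCl3, −30 °C; then L-proline (30 mol %), PhNO, 4 °C; short silica plug, used at once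
Reagents that add atoms: nitrosobenzene O=Nc1ccccc1
Why: Cycle-specific organocascade (iminium transfer hydrogenation, then enamine α-aminoxylation): the imidazolidinone shields one face of the E/Z-equilibrating iminium ion so hydride sets C5 as S, and L-proline directs O-attack of nitrosobenzene to set C6 as R under catalyst control; these are the first stereocenters of the route.

Step 4
Reactants: 7 tert-butyldimethyl(pent-4-yn-1-yloxy)silane
Product: 10 (3E)-7-(tert-butyldimethylsilyloxy)-4-methylhept-3-en-1-ol, via alkenylalane 8 (not isolated), via lithium alanate 9 (not isolated)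
Conditions: AlMe3, Cp2ZrCl2 (25 mol %), CH2Cl2, 0 to 25 °C; n-BuLi, THF, −78 °C; oxirane, −78 to 0 °C; aq. potassium sodium tartrate
Reagents that add atoms: trimethylaluminium C[Al](C)C; oxirane C1CO1
Why: Negishi zirconium-catalysed syn-carboalumination places Me and Al cis on the alkyne, and the derived alanate opens oxirane with retention, which fixes the (E)-trisubstituted C10=C11 olefin.

Step 5
Reactants: 10 (3E)-7-(tert-butyldimethylsilyloxy)-4-methylhept-3-en-1-ol
Product: 11 (3E)-7-(tert-butyldimethylsilyloxy)-4-methylhept-3-enal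
Conditions: Dess–Martin periodinane, NaHCO3, CH2Cl2, 0 °C; used crude
Reagents that add atoms: none
Why: Buffered Dess–Martin oxidation gives the β,γ-unsaturated aldehyde without base-induced conjugation of the olefin.

Step 6
Reactants: 11 (3E)-7-(tert-butyldimethylsilyloxy)-4-methylhept-3-enal
Product: 12 methyl (2Z,5E)-2-(bromomethyl)-9-(tert-butyldimethylsilyloxy)-6-methylnona-2,5-dienoate
Conditions: trimethyl 2-phosphonoacrylate, MgBr2·OEt2 (2 equiv), CH2Cl2/THF, −20 to 25 °C
Reagents that add atoms: trimethyl 2-phosphonoacrylate C=C(C(=O)OC)P(=O)(OC)OC; magnesium bromide diethyl etherate Br[Mg]Br.CCOCC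
Why: Proposed new method: bromide from MgBr2 adds in conjugate fashion to the doubly activated alkene of the phosphonoacrylate, giving the same magnesium-chelated phosphonoenolate that olefinates aldehydes under MgBr2/Et3N Horner–Wadsworth–Emmons conditions, so the base-sensitive aldehyde is converted without amine base into the C8=Cα bond with the ester trans to the chain (2Z, CH2Br cis to the chain); the closest known reactions are thiolate- or alkoxide-triggered Michael–HWE sequences of 2-phosphonoacrylates and MgI2- or TiCl4-mediated halo-aldol reactions.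

Step 7
Reactants: 6 (2R,3S)-7-iodo-3-methyl-2-(phenylaminooxy)oct-7-enal; 12 methyl (2Z,5E)-2-(bromomethyl)-9-(tert-butyldimethylsilyloxy)-6-methylnona-2,5-dienoate
Product: 15 (4S,5R)-4-[(2E)-6-(tert-butyldimethylsilyloxy)-3-methylhex-2-en-1-yl]-5-[(1R,2S)-6-iodo-2-methyl-1-(phenylaminooxy)hept-6-en-1-yl]-3-methylideneoxolan-2-one, via allylindium 13 (not isolated), via hydroxy ester 14 (not isolated)
Conditions: indium powder, THF/H2O (1:1), 25 °C; then TsOH·H2O (cat.), CH2Cl2, 25 °C
Reagents that add atoms: none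
Why: Indium-mediated Barbier allylation in water through a chelated (Cram-chelate) cyclic transition state, in which indium bridges the aldehyde oxygen and the α-aminoxy group, delivers the γ-carbon of the (Z)-allylindium syn to the C6 oxygen with syn simple diastereoselection (7R, 8S), and acid then closes the cis-fused α-methylene-γ-butyrolactone.

Step 8
Reactants: 15 (4S,5R)-4-[(2E)-6-(tert-butyldimethylsilyloxy)-3-methylhex-2-en-1-yl]-5-[(1R,2S)-6-iodo-2-methyl-1-(phenylaminooxy)hept-6-en-1-yl]-3-methylideneoxolan-2-one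
Product: 17 (4S,5R)-4-[(2E)-6-hydroxy-3-methylhex-2-en-1-yl]-5-[(1R,2S)-1-hydroxy-6-iodo-2-methylhept-6-en-1-yl]-3-methylideneoxolan-2-one, via silyl ether 16 (not isolated)
Conditions: zinc dust, AcOH/THF/H2O (3:1:1), 25 °C, 16 h
Reagents that add atoms: none
Why: Zinc in acetic acid cleaves the N–O bond reductively and the aqueous acid removes the primary silyl ether in the same pot (reductive N–O cleavage, then acid desilylation), while vinyl iodide, lactone and olefins are left alone.

Step 9
Reactants: 17 (4S,5R)-4-[(2E)-6-hydroxy-3-methylhex-2-en-1-yl]-5-[(1R,2S)-1-hydroxy-6-iodo-2-methylhept-6-en-1-yl]-3-methylideneoxolan-2-one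
Product: 18 (4E)-6-[(2R,3S)-2-[(1R,2S)-1-hydroxy-6-iodo-2-methylhept-6-en-1-yl]-4-methylidene-5-oxooxolan-3-yl]-4-methylhex-4-enal
Conditions: TEMPO (2,2,6,6-tetramethylpiperidin-1-oxyl, 10 mol %), PhI(OAc)2, CH2Cl2, 25 °C
Reagents that add atoms: none
Why: Oxoammonium (TEMPO/PhI(OAc)2) oxidation is selective for the primary alcohol over the hindered secondary C6 alcohol.

Step 10
Reactants: 18 (4E)-6-[(2R,3S)-2-[(1R,2S)-1-hydroxy-6-iodo-2-methylhept-6-en-1-yl]-4-methylidene-5-oxooxolan-3-yl]-4-methylhex-4-enal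
Product: 20 macrocyclic diol lactone (5S,6R,7R,8S,14R; 10E olefin; the target without the epoxide oxygen), via alkenylchromium 19 (not isolated)
Conditions: CrCl2 (4 equiv), Kishi oxazoline–sulfonamide ligand N-[2-(4-isopropyl-4,5-dihydrooxazol-2-yl)-6-methylphenyl]methanesulfonamide (enantiomer that gives 14R, to be fixed in a model coupling), Et3N, NiCl2(2,9-dimethyl-1,10-phenanthroline) (10 mol %), MeCN, 25 °C, 2 mM, slow addition
Reagents that add atoms: none
Why: Nozaki–Hiyama–Kishi macrocyclization: nickel activates the vinyl iodide and hands the alkenyl group to chromium, and the alkenylchromium adds to the aldehyde at high dilution with the chiral sulfonamide ligand on chromium selecting the aldehyde face (14R); free OH, lactone and enoate are tolerated.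

Step 11
Reactants: 20 macrocyclic diol lactone (5S,6R,7R,8S,14R; 10E olefin)
Product: 21 CNP0124069.1 (5S,6R,7R,8S,10R,11R,14R)
Conditions: Shi ketone (1,2:4,5-di-O-isopropylidene-β-D-erythro-2,3-hexodiulo-2,6-pyranose, 30 mol %), Oxone (2KHSO5·KHSO4·K2SO4), K2CO3, Bu4NHSO4, MeCN/dimethoxymethane/aq. Na2B4O7 buffer, 0 °C
Reagents that add atoms: potassium peroxymonosulfate (active part of Oxone) [K+].[O-]S(=O)(=O)OO
Why: Shi epoxidation: the chiral dioxirane from the D-fructose-derived ketone attacks the electron-rich (E)-trisubstituted olefin through a spiro transition state to give the (10R,11R)-epoxide, leaving the 1,1-disubstituted allylic-alcohol olefin and the electron-poor α-methylene lactone untouched.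

## Compound list

1 | hept-6-yn-2-one | CC(=O)CCCC#C | starting material
2 | 6-iodohept-6-en-2-one | CC(=O)CCCC(I)=C | intermediate
3 | (1E,2E)-N-cyclohexyl-7-iodo-3-methylocta-2,7-dien-1-imine (azadiene, not isolated) | C=C(I)CCC/C(C)=C/C=N/C1CCCCC1 | intermediate
4 | (2E)-7-iodo-3-methylocta-2,7-dienal (E/Z mixture; E isomer drawn) | O=C/C=C(\C)CCCC(I)=C | intermediate
5 | (3S)-7-iodo-3-methyloct-7-enal (not isolated) | O=CC[C@@H](C)CCCC(I)=C | intermediate
6 | (2R,3S)-7-iodo-3-methyl-2-(phenylaminooxy)oct-7-enal | O=C[C@H](ONc1ccccc1)[C@@H](C)CCCC(I)=C | intermediate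
7 | tert-butyldimethyl(pent-4-yn-1-yloxy)silane | C#CCCCO[Si](C)(C)C(C)(C)C | starting material
8 | (E)-alkenyldimethylalane (not isolated) | C[Al](C)/C=C(\C)CCCO[Si](C)(C)C(C)(C)C | intermediate
9 | lithium butyl(alkenyl)dimethylalanate (not isolated) | [Li+].CCCC[Al-](C)(C)/C=C(\C)CCCO[Si](C)(C)C(C)(C)C | intermediate
10 | (3E)-7-(tert-butyldimethylsilyloxy)-4-methylhept-3-en-1-ol | OCC/C=C(\C)CCCO[Si](C)(C)C(C)(C)C | intermediate
11 | (3E)-7-(tert-butyldimethylsilyloxy)-4-methylhept-3-enal | O=CC/C=C(\C)CCCO[Si](C)(C)C(C)(C)C | intermediate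
12 | methyl (2Z,5E)-2-(bromomethyl)-9-(tert-butyldimethylsilyloxy)-6-methylnona-2,5-dienoate | COC(=O)/C(CBr)=C/C/C=C(\C)CCCO[Si](C)(C)C(C)(C)C | intermediate
13 | allylindium dibromide derived from 12 (not isolated) | COC(=O)/C(C[In](Br)Br)=C/C/C=C(\C)CCCO[Si](C)(C)C(C)(C)C | intermediate
14 | methyl (3S,4R,5R,6S)-3-[(2E)-6-(tert-butyldimethylsilyloxy)-3-methylhex-2-en-1-yl]-4-hydroxy-10-iodo-6-methyl-2-methylidene-5-(phenylaminooxy)undec-10-enoate (not isolated) | C=C(I)CCC[C@H](C)[C@@H](ONc1ccccc1)[C@H](O)[C@@H](C/C=C(\C)CCCO[Si](C)(C)C(C)(C)C)C(=C)C(=O)OC | intermediate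
15 | (4S,5R)-4-[(2E)-6-(tert-butyldimethylsilyloxy)-3-methylhex-2-en-1-yl]-5-[(1R,2S)-6-iodo-2-methyl-1-(phenylaminooxy)hept-6-en-1-yl]-3-methylideneoxolan-2-one | C=C(I)CCC[C@H](C)[C@@H](ONc1ccccc1)[C@@H]1OC(=O)C(=C)[C@@H]1C/C=C(\C)CCCO[Si](C)(C)C(C)(C)C | intermediate
16 | (4S,5R)-4-[(2E)-6-(tert-butyldimethylsilyloxy)-3-methylhex-2-en-1-yl]-5-[(1R,2S)-1-hydroxy-6-iodo-2-methylhept-6-en-1-yl]-3-methylideneoxolan-2-one (not isolated) | C=C(I)CCC[C@H](C)[C@@H](O)[C@@H]1OC(=O)C(=C)[C@@H]1C/C=C(\C)CCCO[Si](C)(C)C(C)(C)C | intermediate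
17 | (4S,5R)-4-[(2E)-6-hydroxy-3-methylhex-2-en-1-yl]-5-[(1R,2S)-1-hydroxy-6-iodo-2-methylhept-6-en-1-yl]-3-methylideneoxolan-2-one | C=C(I)CCC[C@H](C)[C@@H](O)[C@@H]1OC(=O)C(=C)[C@@H]1C/C=C(\C)CCCO | intermediate
18 | (4E)-6-[(2R,3S)-2-[(1R,2S)-1-hydroxy-6-iodo-2-methylhept-6-en-1-yl]-4-methylidene-5-oxooxolan-3-yl]-4-methylhex-4-enal | C=C(I)CCC[C@H](C)[C@@H](O)[C@@H]1OC(=O)C(=C)[C@@H]1C/C=C(\C)CCC=O | intermediate
19 | alkenylchromium dichloride derived from 18 (trivalent chromium, not isolated) | C=C([Cr](Cl)Cl)CCC[C@H](C)[C@@H](O)[C@@H]1OC(=O)C(=C)[C@@H]1C/C=C(\C)CCC=O | intermediate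
20 | macrocyclic diol lactone: 14-membered carbocycle with CH2= on C1, Me on C5 and C11, OH on C6 and C14, 10E olefin, cis-fused 3-methylideneoxolan-2-one across C7(O)/C8; 5S,6R,7R,8S,14R | C=C1CCC[C@H](C)[C@@H](O)[C@@H]2OC(=O)C(=C)[C@@H]2C/C=C(\C)CC[C@H]1O | intermediate
21 | CNP0124069.1: as 20 with the (10R,11R)-epoxide; 5S,6R,7R,8S,10R,11R,14R | C=C1CCC[C@H](C)[C@@H](O)[C@@H]2OC(=O)C(=C)[C@@H]2C[C@H]2O[C@]2(C)CC[C@H]1O | target

## Step count and risks

Total steps: 11. Longest linear sequence: 8 (steps 4, 5, 6, 7, 8, 9, 10, 11, or equally 1, 2, 3, 7, 8, 9, 10, 11).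

Three steps most likely to fail:

Step 6 (the proposed new bromide-triggered Michael–HWE). Bromide may not add efficiently to the phosphonoacrylate, or the magnesium enolate may olefinate slowly. The fallback uses known chemistry, sets out from 11 and returns at 12. Aldehyde 11 is treated with the α-(methoxycarbonyl)vinylalane generated from methyl propiolate, i-Bu2AlH and N-methylmorpholine N-oxide (THF, 0 °C, vinylalumination) to give the Baylis–Hillman-type alcohol methyl (5E)-9-(tert-butyldimethylsilyloxy)-3-hydroxy-6-methyl-2-methylidenenon-5-enoate F1 (racemic at the carbinol, which is lost in the next operation). NBS/Me2S (CH2Cl2, 0 °C) then converts F1 with allylic transposition into the (2Z)-bromide 12.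

Step 10 (macrocyclization and C14 control). The ring closure may give low yield or the wrong C14 epimer if ligand control is weak in the intramolecular setting. The fallback sets out from 18 and returns at 20. Ligand-free closure (CrCl2, NiCl2 1 mol %, DMSO, 25 °C, 2 mM) gives the macrocyclic diol as a C14 epimer mixture F2. MnO2 (CH2Cl2) oxidises only the allylic C14 alcohol to the macrocyclic enone F3. Reduction with (S)-2-methyl-CBS-oxazaborolidine and catecholborane (toluene, −78 °C) then sets 14R by reagent control (alkenyl as the large group) and gives 20.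

Step 11 (late Shi epoxidation). The macrocycle may expose the wrong olefin face to the dioxirane, and the lactone is exposed to pH 10 buffer. The fallback sets out from 17 and returns at 21. Shi epoxidation is run on the conformationally free acyclic diol 17 under the step 11 conditions, giving the (10R,11R)-epoxy diol F4 under pure catalyst control. TEMPO/PhI(OAc)2 with NaHCO3 gives the epoxy aldehyde F5 (buffered to prevent attack of the C14 hydroxyl on the epoxide). The Nozaki–Hiyama–Kishi closure of step 10 on F5 then gives 21 directly.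

## Further compounds

F1 | step 6 | methyl (5E)-9-(tert-butyldimethylsilyloxy)-3-hydroxy-6-methyl-2-methylidenenon-5-enoate (racemic) | COC(=O)C(=C)C(O)C/C=C(\C)CCCO[Si](C)(C)C(C)(C)C
F2 | step 10 | macrocyclic diol lactone as C14 epimer mixture (5S,6R,7R,8S; 10E) | C=C1CCC[C@H](C)[C@@H](O)[C@@H]2OC(=O)C(=C)[C@@H]2C/C=C(\C)CCC1O
F3 | step 10 | macrocyclic C14 enone (5S,6R,7R,8S; 10E) | C=C1CCC[C@H](C)[C@@H](O)[C@@H]2OC(=O)C(=C)[C@@H]2C/C=C(\C)CCC1=O
F4 | step 11 | acyclic (10R,11R)-epoxy diol derived from 17 | C=C(I)CCC[C@H](C)[C@@H](O)[C@@H]1OC(=O)C(=C)[C@@H]1C[C@H]1O[C@]1(C)CCCO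
F5 | step 11 | acyclic (10R,11R)-epoxy aldehyde | C=C(I)CCC[C@H](C)[C@@H](O)[C@@H]1OC(=O)C(=C)[C@@H]1C[C@H]1O[C@]1(C)CCC=O
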